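All runs are simulated on assumed constants, noise included.

Early times in the dawn run already lay on a line: total product stood at 4.30% after 20.0 min and 17.5% after 90.0 min, so I could read one rate from it.

| flask | left-handed substrate | right-handed substrate | coupling partner | protic impurity | free catalyst | stray impurity | remark | time |
|---|---|---|---|---|---|---|---|---|
| noon | 15 mM | 15 mM | 22.5 mM | 0.30 mM | 75 µM | 36 µM | run made earlier |  |
| dusk | 15 mM | 15 mM | 22.5 mM | 0.30 mM | 75 µM | 57 µM | run made earlier |  |
| dawn | 15 mM | 15 mM | 45 mM | 0.30 mM | 75 µM | 26 µM | run made earlier |  |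
| flask | 15 mM | 15 mM | 22.5 mM | 0.300 mM | 75 µM | 26 µM |  | 2.0 h |

| run | time / min | left-handed product / % | right-handed product / % | left-handed substrate / % |
|---|---|---|---|---|
| noon | 5.00 | 0 | 0.7 | 50.0 |
| noon | 15.0 | 1.2 | 0.9 | 49.4 |
| noon | 25.0 | 2.3 | 0.4 | 49.4 |
| noon | 40.0 | 1.6 | 0.9 | 47.7 |
| noon | 60.0 | 2.6 | 1.0 | 47.3 |
| noon | 80.0 | 4.4 | 2.8 | 47.4 |
| noon | 90.0 | 4.9 | 2.8 | 47.2 |
| dusk | 8.00 | 0.3 | 0.3 | 50.2 |
| dusk | 12.0 | 0 | 1.3 | 49.7 |
| dusk | 20.0 | 0.3 | 0.4 | 50.1 |
| dusk | 25.0 | 0 | 0.8 | 49.6 |
| dusk | 40.0 | 1.5 | 1.4 | 49.3 |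
| dusk | 60.0 | 0.9 | 1.1 | 48.8 |
| dusk | 90.0 | 1.4 | 0.9 | 48.2 |
| dawn | 20.0 | 3.1 | 1.2 | 48.4 |
| dawn | 40.0 | 5.1 | 3.2 | 45.2 |
| dawn | 60.0 | 7.8 | 4.8 | 43.7 |
| dawn | 80.0 | 10.4 | 5.1 | 41.7 |
| dawn | 90.0 | 10.3 | 7.2 | 40.5 |

(standard deviation of a reading: 0.5 percentage points)

- free catalyst is single-handed; left-handed substrate and right-handed substrate are mirror images of each other, charged as a racemate, each of them at the stated concentration
- an excess is the difference of the two amounts in percent of their sum
- an excess is below zero if the other one leads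

- excess of left-handed product over right-handed product in the product at 12 min
- excess of left-handed product over right-handed product in the product at 2.0 h
- part of the left-handed substrate and right-handed substrate charged together that has reacted at 2.0 h

How much catalyst worked? I took the charge of free catalyst minus the stray impurity, 49.0 µM in both the dawn run and the flask.

How fast did it turn? I divided the product rate read in the dawn run by that amount and by [coupling partner], and called the result the turnover constant, 26.5 L mol⁻¹ min⁻¹: turns of each working catalyst per unit time and per unit [coupling partner]. At fixed working catalyst, this rule is pseudo-first-order in partner. Carried to the noon and dusk runs, it gave 6.96% and 3.21% of product against 7.70% and 2.30% read at 90.0 min. A sum of two readings scatters by 0.71 percentage points, so I kept the rule.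

What did it give the flask? At the charged [coupling partner] one turn took 1.68 min, so in 2.0 h I reckoned 11.7% reacted.

Which hand led? The pooled dawn readings gave an excess of 26.1% for left-handed product. I used it for both times.

The forecast gave excesses of 25% (10% to 38%) at 12 min and 24% (16% to 32%) at 2.0 h, and 11% (8.5% to 14%) reacted, with “no firm sign that the excess changes with time”. Its excesses lay 1.1 points and 2.1 points under mine, its conversion 0.70 points under mine.

The flask gave 22.2%, 20.8% and 11.4% in that order, and the forecast held.

    free catalyst + left-handed substrate ⇌ catalyst intermediate A (K = 32.0 L mol⁻¹, k = 85400 L mol⁻¹ min⁻¹)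
    free catalyst + right-handed substrate ⇌ catalyst intermediate B (K = 1350 L mol⁻¹, k = 5100 L mol⁻¹ min⁻¹)
    coupling partner + catalyst intermediate A → free catalyst + left-handed product (k = 732 L mol⁻¹ min⁻¹)
    coupling partner + catalyst intermediate B → free catalyst + right-handed product (k = 12.0 L mol⁻¹ min⁻¹)
    left-handed substrate ⇌ right-handed substrate (k = 0.0291 min⁻¹)
    coupling partner + protic impurity → quenched reagent (k = 36.1 L mol⁻¹ min⁻¹)
    free catalyst + stray impurity → spent catalyst (k = 3.82 × 10⁵ L mol⁻¹ min⁻¹)

The excess slipped by 1.4 points between the two times, and the step of coupling partner with protic impurity made no difference to the excess or the conversion at the asked time. With 84% of the partner left at 2.00 h, 26.5 L mol⁻¹ min⁻¹ stretches a turn from 1.68 min to 2.00 min.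

In the neighbour charged with 5.6 mM of coupling partner, 26.5 L mol⁻¹ min⁻¹ gives a turn of 6.74 min and 2.90% reacted. The computed result is 2.81%.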